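Readings and results come from a simulation with made-up constants.

Slowness is what both runs show first. In the winter run Z has reached 0.8% after 1.04 d, and in the dawn run, with more G, it stands at 0.9% after 20.0 h. Between its last two readings the winter run gains, as a fraction of the E and D charged, 0.0356 d⁻¹.

| flask | E | D | G | X | remark |
|---|---|---|---|---|---|
| dawn | 0.13 M | 0.13 M | 0.195 M | 3.8 mM | the very flask that is asked about, followed so far |
| winter | 0.13 M | 0.13 M | 0.13 M | 3.8 mM | run made earlier |
| flask | 0.13 M | 0.13 M | 0.195 M | 3.8 mM |  |

dawn run (percent of the E and D together charged)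

| time / h | Z / % | E / % |
|---|---|---|
| 2.00 | 0 | 50.2 |
| 5.00 | 0.3 | 50.0 |
| 10.0 | 0.5 | 50.1 |
| 15.0 | 0.3 | 49.8 |
| 20.0 | 0.9 | 48.8 |

winter run (percent of the E and D together charged)

| time / d | Z / % | E / % |
|---|---|---|
| 0.250 | 0.4 | 49.8 |
| 0.500 | 0.3 | 50.1 |
| 1.04 | 0.8 | 48.6 |
| 1.67 | 2.9 | 46.6 |
| 4.00 | 11.2 | 38.2 |

(each reading ± 0.3 percentage points)

- Q is single-handed; E and D are mirror images of each other, charged as a racemate, each of them at the stated concentration
- solid, in amounts per volume of the solution: G
- candidate steps: G <-> L; L + Q + E -> Q + Z; L + Q + D -> Q + J; X <-> Q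
- at the start none of G is in solution
- no earlier run changes the charge of X; that part of a forecast is a guess

- factor on the rate of making Z when 20% of the E and D together are converted if X is charged twice over
- factor on the rate when 20% of the E and D together are converted if X is charged at 20 mM instead

Take the main step first, with L and Q steady. The rate goes with L, Q and E. At a fixed conversion E is the same, so time drops out and the factor is that on Q: 2 for a doubled charge and 5.26 for 20 mM. Now add X <-> Q. One X gives one Q, so at equal times the share of the catalyst that is Q is the same for any charge, and we keep the factors.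

Now add the dissolving of G. L is used in proportion to Q but renewed at its own pace, so more Q holds L lower. We take the lag as the dissolving time, and L as high as the whole G of the winter run. Use then takes, as a fraction of that L, 0.0712 d⁻¹, and multiplying by the lag gives 0.0741: this is s, the use-to-renewal ratio, as we estimate it. In a steady state L stands lower by 1 + s, so a charge factor n gives n(1 + s)/(1 + ns). Our reckoning is 1.87 and 4.07.

The forecast gave 1.8 (1.2 to 2.1) and 4 (1.6 to 5.5), noting that “dissolution of G may partly cap the rate”. The flask gives 1.80 and 3.55, both lower than our figures.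

    G ⇌ L, rate k1*(cs1 - [L]) while solid is left; crystals form when [L] > cs1 (solubility = 0.0650 M, k = 9.60 × 10⁻⁴ min⁻¹)
    L + Q + E → Q + Z (k = 1.10 M⁻² min⁻¹)
    L + Q + D → Q + J (k = 0.100 M⁻² min⁻¹)
    X ⇌ Q (K = 0.350, k = 2.70 × 10⁻⁴ min⁻¹)

In the flask at 5.00 d, the step to Z has a half-life for L of 4.9 d, far longer than the 0.501 d of dissolving, and with the step to J, which uses L 7.9 times more slowly than the step to Z does, s comes to 0.115. With this s the rule gives 1.81 for the doubled charge, where the flask has 1.80, and 3.66 for the charge of 20 mM, where Q is 24.8% of the catalyst at the same conversion and the flask has 3.55.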